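The leftover of starting complex is best read together with the far end of the chain. Call it c(start), the complex with two exchanged c(two) and the complex with one exchanged c(one), all in percent of the starting complex charged. Then c(start) and c(two) are the two amounts to watch, and c(one) is what they leave.

| setting | amber | ochre | red | cedar | alder | birch |
|---|---|---|---|---|---|---|
| starting complex | 0.10 M | 0.10 M | 0.10 M | 0.10 M | 0.10 M | 0.10 M |
| incoming ligand | 0.10 M | 0.18 M | 0.42 M | 0.0950 M | 0.190 M | 0.380 M |
| remark | run made earlier | run made earlier | run made earlier |  |  |  |
| time |  |  |  | 25 min | 25 min | 25 min |

| run | time / min | starting complex / % | complex with one exchanged / % | complex with two exchanged / % |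
|---|---|---|---|---|
| amber | 3.00 | 45.7 | 49.1 | 7.1 |
| amber | 8.00 | 31.6 | 58.7 | 10.8 |
| amber | 15.0 | 30.9 | 61.3 | 10.1 |
| amber | 25.0 | 29.5 | 63.1 | 9.2 |
| ochre | 3.00 | 22.1 | 64.2 | 13.1 |
| ochre | 8.00 | 12.9 | 67.8 | 18.9 |
| ochre | 15.0 | 10.9 | 68.2 | 20.4 |
| ochre | 25.0 | 12.3 | 66.9 | 20.7 |
| red | 6.00 | 4.9 | 50.0 | 47.4 |
| red | 12.0 | 3.6 | 43.7 | 52.0 |
| red | 20.0 | 4.2 | 39.9 | 55.6 |
| red | 25.0 | 6.0 | 38.1 | 56.5 |

(each reading ± 1 percentage point)

- a reading or a percentage of complex with one exchanged counts all its forms, free or not

- which of these there is most of at the end, counted by the starting complex in it, cedar (complex with one exchanged / complex with two exchanged / starting complex)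
- which of these there is most of at the end, counted by the starting complex in it, alder (complex with one exchanged / complex with two exchanged / starting complex)
- which of these there is most of at the end, counted by the starting complex in it, birch (complex with one exchanged / complex with two exchanged / starting complex)
- the largest of these amounts at the end, in percent of the starting complex charged, cedar
- the largest of these amounts at the end, in percent of the starting complex charged, alder
- the largest of these amounts at the end, in percent of the starting complex charged, birch

The textbook disproportionation quotient, c(start)·c(two)/c(one)², climbs from 0.0682 in amber to 0.234 in red. So take the balance mean, the square root of c(start)·c(two) 16.5 %, averaged over the last two readings of each run; those values span 14.9 % to 18.4 %.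

With g held, the ratio r = c(two)/c(start) gives both amounts. Complex with two exchanged overtakes c(one) at c(two) = 47.1 %, which is r = 8.21. Starting complex leads below r = 0.122.

My reckoning takes c(two) on straight lines through the last readings: cedar 8.48 %, alder 22.2 %, birch 50.5 %. Then g gives c(one) of 59.4 % in cedar and 65.5 % in alder, while birch passes the threshold.

The forecast, resolving to “interpolate the 25 min readings”, says complex with one exchanged at 61.5 % for cedar, complex with one exchanged at 66 % for alder and complex with two exchanged at 52 % for birch. It stands above me by 1.9 percentage points on cedar, 0.39 points on alder and 1.5 points on birch.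

The flasks give complex with one exchanged at 60.3 % in cedar, complex with one exchanged at 66.6 % in alder and complex with two exchanged at 51.5 % in birch.

    starting complex + incoming ligand ⇌ leaving ligand + complex with one exchanged (K = 2.24, k = 5.29 M⁻¹ min⁻¹)
    complex with one exchanged + incoming ligand ⇌ leaving ligand + complex with two exchanged (K = 1.92, k = 2.14 M⁻¹ min⁻¹)
    crystals ⇌ complex with one exchanged, rate k3*(cs3 - [complex with one exchanged]) while solid is left; crystals form when [complex with one exchanged] > cs3 (solubility = 17.0 mM, k = 2.55 min⁻¹)

In alder the second step's relaxation half-life of 1.96 min is short against the 25 min, and crystals still hold 49.6 %. Birch's 51.5 % of complex with two exchanged lies 4.4 points above the threshold reckoned from g.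

In a neighbour flask, the same as alder but with 0.048 M of incoming ligand, 61.0 % of starting complex remains. So g gives c(two) = 4.46 % and r = 0.0732, below the lower threshold. The computed neighbour flask holds 3.75 % of complex with two exchanged, with starting complex leading.

Readings and results were generated by integration on assumed constants; the scatter is artificial.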